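The leftover is what you are after here: in both earlier runs the readings of D fall away after their highest value, so the number asked is what survives that fall, and you can reckon it from the rate of the fall.

| flask | Q | L | remark | time | volume of the second phase over the first |
|---|---|---|---|---|---|
| dusk | 0.018 M | 4 equiv | run made earlier |  |  |
| dawn | 0.12 M | 4 equiv | run made earlier |  |  |
| Wednesday's | 0.012 M | 4.00 equiv |  | 5.0 d | 0.50 |
| Sunday's | 0.025 M | 4.00 equiv |  | 5.0 d | 0.50 |
| Tuesday's | 0.050 M | 4.00 equiv |  | 5.0 d | 0.50 |
| Monday's | 0.10 M | 4.00 equiv |  | 5.0 d | 0.50 |

| run | time / d | D / % |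
|---|---|---|
| dusk | 0.125 | 13 |
| dusk | 0.417 | 51 |
| dusk | 0.625 | 50 |
| dusk | 1.04 | 38 |
| dusk | 1.67 | 20 |
| dusk | 2.08 | 15 |
| dusk | 2.50 | 11 |
| dawn | 0.333 | 64 |
| dawn | 0.625 | 48 |
| dawn | 1.04 | 30 |
| dawn | 1.25 | 23 |
| dawn | 1.67 | 19 |
| dawn | 2.00 | 13 |
| dawn | 2.50 | 9 |

(scatter of a reading: 1.5 percentage points)

- D is meant together with its Z
- in the second phase: L, Z; everything else is in the first
- charges count per volume of the first phase; a concentration in a rate is the amount of a species over the volume of its own phase; every rate counts per litre of the first phase
- steps thought possible: J <-> L; Q + J -> D; D <-> Z; D -> X; 2 J -> E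
- the earlier runs hold the two phases in the same ratio of volumes as the flask asked about
- the concentration of D that is asked is that of its free form alone
- "hardly changes" means that all values lie within two and a half points (for a concentration: within two and a half percent of the largest)

- [D] (only what is free in solution, in the first phase) at the end for Wednesday's, Sunday's, Tuesday's, Monday's, in this order
- how that number moves from the first to the last of them (hardly changes / rises all the way / falls all the way / falls, then rises / rises, then falls)

1. Start with the dawn run, where the readings of D, meant with its Z, fall between 0.333 d and 1.04 d at a rate of 1.07 d⁻¹, as read through a scatter of 1.5 percentage points.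

2. Between 1.25 d and 2.50 d the same run falls at 0.751 d⁻¹, slower than before. Call this the tail constant: the logarithm of the ratio of two late readings over the time between them, an apparent first-order rate constant. The dusk run reads nearly the same, 0.720 d⁻¹, with a charge smaller by a factor of 6.67, so I carry one tail constant across the charges.

3. The slowing factor is 0.700. I read it as Z taking up part of D while the step to X runs on the free part, which makes this factor my free share.

4. Over the remaining time the slower rate leaves twice what the early rate would. From the last dawn reading of 9%, you expect 1.38% of the charge as D with Z, and 0.966% free. I carry that fraction to each flask, so my [D] rises all the way.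

The forecast gives 1.400 × 10⁻⁴ M, 2.800 × 10⁻⁴ M, 5.200 × 10⁻⁴ M and 9.500 × 10⁻⁴ M, rises all the way, which as fractions of the charge run from 1.17% to 0.950% where I hold one fraction, reasoning that “Free D therefore scales almost proportionally with the charge”.

The flask gives 8.76 × 10⁻⁵ M, 1.67 × 10⁻⁴ M, 3.18 × 10⁻⁴ M and 6.16 × 10⁻⁴ M, rises all the way.

    J ⇌ L, rate k1*([J] - [L]/K1) per volume of the first phase (partition coefficient = 0.810, kL = 0.0190 h⁻¹)
    Q + J → D (k = 14.0 M⁻¹ h⁻¹)
    D ⇌ Z, rate k3*([D] - [Z]/K3) per volume of the first phase (partition coefficient = 1.40, kL = 0.0320 h⁻¹)
    D → X (k = 0.0820 h⁻¹)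
    2 J → E (k = 0.180 M⁻¹ h⁻¹)

In Wednesday's flask, D with its Z from 2.50 d to the end gives a tail constant of 0.690 d⁻¹, a half-life of 1.00 d, longer than the 0.35 d of D going to X alone. The ratio of this tail constant to the 1.97 d⁻¹ of D going to X is 35.1%, lower than my slowing factor of 0.700, and of the 2.09% of D with Z standing at the end in Wednesday's flask it makes 0.734% of the charge, where that flask holds 0.730% free. In Monday's flask the tail constant is 0.688 d⁻¹, so the ratio is 34.9%, which of 1.77% makes 0.618%, and Monday's flask holds 0.616% free.

The data stem from a simulated flask with made-up constants, noise included.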